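At its first reading, 0.500 min, the east run stands at 19.2% target, and its readings from 2.50 min on average 25.5%, so the first reading is 75.2% of that mean. The south-east run, with a quarter of the free catalyst, averages 27.9% from 6.00 min on, and it passes the same share of that, 21.0%, at 2.20 min, by a straight line between its readings at 1.33 min and 2.50 min.

| flask | starting material | second substrate | reagent | protic impurity | free catalyst | remark |
|---|---|---|---|---|---|---|
| south-east | 0.010 M | 5 mM | 5 mM | 1 mM | 0.30 mM | run made earlier |
| east | 0.010 M | 5 mM | 5 mM | 1 mM | 1.2 mM | run made earlier |
| north-west | 0.015 M | 5 mM | 5 mM | 1 mM | 0.60 mM | run made earlier |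
| flask | 0.010 M | 5.00 mM | 5.00 mM | 1.00 mM | 0.60 mM |  |

| run | time / min | target / % |
|---|---|---|
| south-east | 0.500 | 7.1 |
| south-east | 1.33 | 14.9 |
| south-east | 2.50 | 23.1 |
| south-east | 4.00 | 25.2 |
| south-east | 6.00 | 27.7 |
| south-east | 8.00 | 28.4 |
| south-east | 10.0 | 27.7 |
| east | 0.500 | 19.2 |
| east | 1.33 | 26.2 |
| east | 2.50 | 25.7 |
| east | 4.00 | 25.5 |
| east | 6.00 | 25.5 |
| east | 8.00 | 26.0 |
| east | 10.0 | 24.9 |
| north-west | 2.00 | 19.8 |
| north-west | 4.00 | 20.9 |
| north-west | 6.00 | 21.5 |
| north-west | 8.00 | 22.0 |
| north-west | 10.0 | 21.0 |

(each reading ± 0.5 percentage points)

- the numbers in the tables scatter by 0.5 percentage points (one standard deviation)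
- what is bound to the catalyst counts as converted

- apparent order in free catalyst when 30% of the starting material are converted (percent change of the rate of making target for one percent more free catalyst charged)

We hold these two times against each other because each run then stands at the same share of its own end, so the different end levels drop out of the ratio. The logarithm of the ratio of the times over that of the catalyst charges gives 1.07, our time exponent: the power of free catalyst by which the time to a fixed share of the end shrinks. It is a reading, an average over the stretch from 0.30 mM to 1.2 mM.

The forecast says 1.2, higher than our reckoning, on the ground that “Extra catalyst then holds more material bound”.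

The simulation gives 1.2, the forecast's value.

    starting material + free catalyst ⇌ catalyst intermediate A (K = 7000 M⁻¹, k = 72.6 M⁻¹ s⁻¹)
    reagent + catalyst intermediate A → free catalyst + target (k = 34.3 M⁻¹ s⁻¹)
    second substrate + free catalyst ⇌ catalyst intermediate B (K = 980 M⁻¹, k = 232 M⁻¹ s⁻¹)
    reagent + catalyst intermediate B → free catalyst + second product (k = 84.4 M⁻¹ s⁻¹)
    starting material + protic impurity → quenched substrate (k = 18.9 M⁻¹ s⁻¹)

The flask reaches 30% conversion at 0.714 min, and twice the free catalyst multiplies that time by 0.408. Our exponent carries the south-east time to 1.05 min for this flask, whose target stands at 21.2% after 1.20 min and at 27.5% after 12.0 min. For the flask with doubled free catalyst it gives a factor of 0.476, so 0.340 min to that conversion, against the 0.291 min which that flask takes.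

The earlier runs and the new flask are simulated from invented constants.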